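Violet left 42.0% of its substrates unreacted at 5.00 h, and that leftover set my reckoning going.

| setting | blue | violet | midnight | winter | summer | spring |
|---|---|---|---|---|---|---|
| left-handed substrate | 0.025 M | 0.10 M | 0.050 M | 0.050 M | 0.050 M | 0.050 M |
| right-handed substrate | 0.025 M | 0.10 M | 0.050 M | 0.050 M | 0.050 M | 0.050 M |
| coupling partner | 3 equiv | 3 equiv | 3.00 equiv | 3.00 equiv | 3.00 equiv | 3.00 equiv |
| free catalyst | 0.2 mol% | 0.2 mol% | 0.2 mol% | 0.2 mol% | 0.2 mol% | 0.2 mol% |
| added ligand | 0.19 mM | 0.19 mM | 0.19 mM | 0.19 mM | 0.19 mM | 0.19 mM |
| temperature | 42 °C | 92 °C | 50 °C | 80 °C | 110 °C | 20 °C |
| remark | run made earlier | run made earlier |  |  |  |  |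
| time |  |  | 40 h | 40 h | 40 h | 40 h |
- blue (time / h: left-handed product / %, right-handed product / %, left-handed substrate / %): 4.00: 0, 0, 50; 10.0: 0, 1, 52; 20.0: 0, 1, 52; 30.0: 1, 0, 47; 40.0: 2, 0, 49
- violet (time / h: left-handed product / %, right-handed product / %, left-handed substrate / %): 0.500: 5, 4, 39; 1.33: 20, 5, 29; 2.50: 27, 13, 23; 4.00: 39, 18, 16; 5.00: 37, 21, 17

(each reading ± 1.5 percentage points)
- free catalyst is single-handed; left-handed substrate and right-handed substrate are mirror images of each other, charged as a racemate, each of them at the stated concentration
- steps that have been proposed: coupling partner + free catalyst + left-handed substrate -> free catalyst + left-handed product; coupling partner + free catalyst + right-handed substrate -> free catalyst + right-handed product; left-handed substrate <-> right-handed substrate; free catalyst -> spent catalyst; 2 free catalyst <-> resting dimer; free catalyst + added ligand <-> idle complex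
- an excess is the difference of the two amounts in percent of their sum
- an excess is below zero if the other one leads
- the best flask by excess of left-handed product over right-handed product; "all alike" if 1.5 percentage points covers them all (midnight / winter / summer / spring / all alike)
- excess of left-handed product over right-handed product at the end, midnight
- excess of left-handed product over right-handed product at the end, winter
- excess of left-handed product over right-handed product at the end, summer
- excess of left-handed product over right-handed product at the end, spring

The coupling partner, 3.00 equiv on the left-handed substrate, is 1.50 on both substrates together, so the substrates were the limiting reagent, and products plus substrates make up the charge. I ranked violet's rates on that balance. Coupling took 0.113 /h of the charge between 2.50 h and 4.00 h, then 0.0100 /h in the last interval, far less, though substrate remained. I read that stall, within the scatter, as the proposed loss of free catalyst. Interconversion came next: violet's left-handed product plus left-handed substrate stood at 55.0% at 4.00 h, above the half charged, a drift of 0.0125 /h, with coupling ten times faster. Slowest was blue, which had converted hardly any of its more dilute charge by 40.0 h.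

So I carried the selectivity factor s, the left-handed coupling rate over the right-handed one at equal substrate, which is the logarithm of the fraction of left-handed substrate remaining over the logarithm of the fraction of right-handed substrate remaining. Violet's readings at 2.50 h, with the right-handed substrate taken from the balance as 37.0%, give s as a rough reading of 2.58, with interconversion set aside. It gives a kinetic excess, s less one over s plus one, of 44.1%. Violet's last two readings give 32.2%. I placed summer, if it stalled like violet, between those two figures. I expected spring to show its own s undisturbed, and to lead if cold raises s, which blue was too thin to show.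

The forecast gave 43% for midnight, 31% for winter, 22% for summer and 50% for spring, with spring best, reasoning “Colder flasks stop early at the kinetic ratio”.

The flasks gave 48.0% for midnight, 32.6% for winter, 35.0% for summer, inside my bracket , and 57.2% for spring, the best.

    coupling partner + free catalyst + left-handed substrate → free catalyst + left-handed product (k = 5.88 /M²/s, Ea = 55.0 kJ/mol)
    coupling partner + free catalyst + right-handed substrate → free catalyst + right-handed product (k = 2.26 /M²/s, Ea = 60.0 kJ/mol)
    left-handed substrate ⇌ right-handed substrate (k = 4.00 × 10⁻⁶ /s, Ea = 128 kJ/mol)
    free catalyst → spent catalyst (k = 1.27 × 10⁻⁵ /s, Ea = 124 kJ/mol)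
    2 free catalyst ⇌ resting dimer, settled at all times (K = 1.10 × 10⁵ /M, ΔH = −45.0 kJ/mol)
    free catalyst + added ligand ⇌ idle complex (K = 11900 /M, k = 0.0892 /M/s, Ea = 57.0 kJ/mol, ΔH = −52.0 kJ/mol)
    (constants at 80 °C)

Spring still held 99% of its left-handed substrate, and its excess turned back into s gives 3.67, above violet's 2.58. Taking ln s as straight in temperature between those two flasks, I stepped on to the neighbour, spring repeated at −5 °C. That gave s of 4.15 and an excess of 61.2%. The neighbour kept 99.9% of its left-handed substrate, and its excess came to 63.4%.

All runs are calculated for an exercise, and the scatter is random.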